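**Plan** (the C19 acyl chain is numbered from its ester carbonyl C1; primed numbers belong to the C11 alkoxy chain)
- Cuts: (a) C4–C5, the C(sp3)–C(sp) bond at the head of the 5,7-diyne; (b) the acyl C1–O bond, so that C1–C4 plus one carbon lost as CO2 is glutaric anhydride; (c) the central sp–sp bond C5′–C6′ of the 4,6-diynol; (d) the butadiynyl–alkyl bond C8–C9 of the long arm; (e) both furan C2–CH2 bonds.
- Forward: furan is lithiated once and the solution is divided between the C4 and the C11 dibromide. The short arm becomes a terminal alkyne and is joined to 5-bromopent-4-yn-1-ol; the diynol opens glutaric anhydride and the free carboxyl is made a tetrachloro-N-hydroxyphthalimide ester. The long arm receives a TMS-butadiynyl unit and is desilylated; the two halves are then joined.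
- Enabling feature: C1 (ester carbonyl) and C5 (first sp carbon) of the acid are 1,5-related through three CH2 groups, i.e. a glutarate in which one carboxyl is replaced by the diyne. C4 can therefore be generated as an unstabilised primary radical by decarboxylation, while the terminal carbon of the conjugated C≡C–C≡C unit carries zinc. The six-membered anhydride ring supplies this unit and the ester bond together; both furan rings, the second diyne and the ester are spectators.
- Stereochemistry: none; the target has no stereocentre and no stereogenic double bond.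

Key step: step 11

Remark: 2-furyllithium is assumed to be stable enough in THF at or below 0 °C to be prepared once, titrated and used in two portions on the same day.

**Step 1**
Reactants: 1 furan
Product: 2 2-furyllithium
Conditions: furan (1.1 equiv), n-BuLi (1.0 equiv), THF, −20 → 0 °C; kept as a titrated THF solution at ≤0 °C under Ar and divided between steps 2 and 8
Reagents that add atoms: n-butyllithium, [Li]CCCC
Why: Directed deprotonation (lithiation) of furan at the acidic C2–H by n-butyllithium should give the 2-lithio species cleanly, the slight excess of furan ensuring that no butyllithium remains to attack the dibromides.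

**Step 2**
Reactants: 2 2-furyllithium; 3 1,4-dibromobutane
Product: 4 2-(4-bromobutyl)furan
Conditions: solution of 2 added to 3 (3 equiv), THF, −78 °C → rt
Reagents that add atoms: none
Why: The heteroaryllithium is alkylated by the primary dibromide in an SN2 reaction, the excess of 3 and inverse addition holding back double alkylation.

**Step 3**
Reactants: 4 2-(4-bromobutyl)furan; 5 lithium acetylide–ethylenediamine complex
Product: 6 2-(hex-5-yn-1-yl)furan
Conditions: DMSO, 10 °C → rt
Reagents that add atoms: none
Why: SN2 displacement of a primary bromide by lithium acetylide in DMSO is the standard route to a terminal alkyne and should leave the 2-alkylfuran untouched.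

**Step 4**
Reactants: 7 pent-4-yn-1-ol
Product: 8 5-bromopent-4-yn-1-ol
Conditions: NBS (1.1 equiv), AgNO3 (10 mol%), acetone, rt, dark
Reagents that add atoms: N-bromosuccinimide, O=C1CCC(=O)N1Br
Why: Silver-catalysed electrophilic bromination of a terminal alkyne gives the 1-bromoalkyne, and it is done on the furan-free partner because NBS brominates furans.

**Step 5**
Reactants: 6 2-(hex-5-yn-1-yl)furan; 8 5-bromopent-4-yn-1-ol
Product: 9 11-(furan-2-yl)undeca-4,6-diyn-1-ol
Conditions: CuCl (5 mol%), NH2OH·HCl (cat.), 30% aq. n-BuNH2, Et2O, 0 °C → rt
Reagents that add atoms: none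
Why: Cadiot–Chodkiewicz coupling of the copper(I) acetylide of 6 with bromoalkyne 8 should give only the unsymmetrical diyne, hydroxylamine keeping copper in the +1 state so that oxidative homocoupling is held back.

**Step 6**
Reactants: 9 11-(furan-2-yl)undeca-4,6-diyn-1-ol; 10 glutaric anhydride
Product: 11 5-{[11-(furan-2-yl)undeca-4,6-diyn-1-yl]oxy}-5-oxopentanoic acid
Conditions: DMAP (10 mol%), pyridine/CH2Cl2, rt; aq. citric acid work-up
Reagents that add atoms: none
Why: DMAP-catalysed alcoholysis of the symmetrical cyclic anhydride forms the ester bond of the target and frees the distal carboxyl in one operation, without protecting group or coupling reagent.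

**Step 7**
Reactants: 11 5-{[11-(furan-2-yl)undeca-4,6-diyn-1-yl]oxy}-5-oxopentanoic acid
Product: 12 1-[11-(furan-2-yl)undeca-4,6-diyn-1-yl] 5-(4,5,6,7-tetrachloro-1,3-dioxoisoindolin-2-yl) pentanedioate
Conditions: TCNHPI (1.05 equiv), DIC (1.1 equiv), DMAP (cat.), CH2Cl2, rt; short silica plug
Reagents that add atoms: N-hydroxytetrachlorophthalimide (TCNHPI), ON1C(=O)c2c(Cl)c(Cl)c(Cl)c(Cl)c2C1=O
Why: Carbodiimide (Steglich-type) esterification of the free acid with the N-hydroxyimide gives the redox-active ester under neutral conditions that the diyne and the furan should tolerate.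

**Step 8**
Reactants: 2 2-furyllithium; 13 1,11-dibromoundecane
Product: 14 2-(11-bromoundecyl)furan
Conditions: second portion of the solution of 2 added to 13 (3 equiv), THF, −78 °C → rt; chromatography (hexanes)
Reagents that add atoms: none
Why: The same heteroaryllithium SN2 alkylation as in step 2, with excess dibromide to favour the monoalkylated product.

**Step 9**
Reactants: 15 1,4-bis(trimethylsilyl)buta-1,3-diyne; 14 2-(11-bromoundecyl)furan
Product: 17 [15-(furan-2-yl)pentadeca-1,3-diyn-1-yl]trimethylsilane, via lithium (trimethylsilyl)butadiynide 16 (not isolated)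
Conditions: MeLi·LiBr (1.0 equiv), THF, rt; then 14, HMPA, −78 °C → rt
Reagents that add atoms: none
Why: Methyllithium cleaves one C(sp)–Si bond of 15 to the lithium butadiynide, which is alkylated by the primary bromide in THF/HMPA (acetylide alkylation) while the remaining TMS group blocks the other terminus.

**Step 10**
Reactants: 17 [15-(furan-2-yl)pentadeca-1,3-diyn-1-yl]trimethylsilane
Product: 18 2-(pentadeca-12,14-diyn-1-yl)furan
Conditions: K2CO3 (0.2 equiv), MeOH/THF, rt; kept cold in solution and used at once
Reagents that add atoms: none
Why: Methoxide-mediated protodesilylation of an alkynylsilane is fast at room temperature and should touch neither the furan nor the chain.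

**Step 11**
Reactants: 12 1-[11-(furan-2-yl)undeca-4,6-diyn-1-yl] 5-(4,5,6,7-tetrachloro-1,3-dioxoisoindolin-2-yl) pentanedioate; 18 2-(pentadeca-12,14-diyn-1-yl)furan
Product: 21 11-(furan-2-yl)undeca-4,6-diyn-1-yl 19-(furan-2-yl)nonadeca-5,7-diynoate, via lithium diynide 19 (not isolated), via diynylzinc chloride 20 (not isolated)
Conditions: 18 (2 equiv), n-BuLi, THF, −78 °C; ZnCl2 (THF), −78 → 0 °C; then 12 (1 equiv), NiCl2·glyme (20 mol%), 4,4′-di-tert-butyl-2,2′-bipyridine (20 mol%), THF/DMF, rt, Ar
Reagents that add atoms: none
Why: Transmetalation of diynylzinc chloride 20 to bipyridine-ligated nickel gives a low-valent Ni–diynyl species that transfers one electron to the tetrachlorophthalimide ester of 12, whose radical anion fragments by N–O cleavage and loss of CO2 to the primary 3-(alkoxycarbonyl)propyl radical; capture of this radical at nickel and reductive elimination from the alkyl(diynyl)nickel(III) forms the C(sp3)–C(sp) bond. The closest known reaction type is the nickel-catalysed decarboxylative alkynylation of redox-active esters with alkynylzinc halides, a radical Negishi-type cross-coupling. No ring is closed and no stereocentre is formed. The step needs chemoselectivity for the activated carboxyl over the alkyl ester, which is secured because only the N-acyloxyimide accepts an electron and organozinc reagents do not add to alkyl esters at room temperature. It also needs capture of the radical at nickel before it attacks a π-system, which the substrate secures because the radical is unstabilised, the nearest alkyne carbon could only be reached by closing a nine-membered ring, and the electron-rich furans are poor partners for a nucleophilic alkyl radical. The coupling site on the diyne is fixed by zinc on the terminal sp carbon, and the helper groups leave in the step itself as CO2 and tetrachlorophthalimide.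

**Compound list**
1 | furan | c1ccoc1 | starting material
2 | 2-furyllithium | [Li]c1ccco1 | intermediate
3 | 1,4-dibromobutane | BrCCCCBr | starting material
4 | 2-(4-bromobutyl)furan | BrCCCCc1ccco1 | intermediate
5 | lithium acetylide–ethylenediamine complex | [Li]C#C.NCCN | starting material
6 | 2-(hex-5-yn-1-yl)furan | C#CCCCCc1ccco1 | intermediate
7 | pent-4-yn-1-ol | OCCCC#C | starting material
8 | 5-bromopent-4-yn-1-ol | OCCCC#CBr | intermediate
9 | 11-(furan-2-yl)undeca-4,6-diyn-1-ol | OCCCC#CC#CCCCCc1ccco1 | intermediate
10 | glutaric anhydride | O=C1CCCC(=O)O1 | starting material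
11 | 5-{[11-(furan-2-yl)undeca-4,6-diyn-1-yl]oxy}-5-oxopentanoic acid | OC(=O)CCCC(=O)OCCCC#CC#CCCCCc1ccco1 | intermediate
12 | 1-[11-(furan-2-yl)undeca-4,6-diyn-1-yl] 5-(4,5,6,7-tetrachloro-1,3-dioxoisoindolin-2-yl) pentanedioate | O=C(CCCC(=O)ON1C(=O)c2c(Cl)c(Cl)c(Cl)c(Cl)c2C1=O)OCCCC#CC#CCCCCc1ccco1 | intermediate
13 | 1,11-dibromoundecane | BrCCCCCCCCCCCBr | starting material
14 | 2-(11-bromoundecyl)furan | BrCCCCCCCCCCCc1ccco1 | intermediate
15 | 1,4-bis(trimethylsilyl)buta-1,3-diyne | C[Si](C)(C)C#CC#C[Si](C)(C)C | starting material
16 | lithium 4-(trimethylsilyl)buta-1,3-diyn-1-ide | [Li]C#CC#C[Si](C)(C)C | intermediate (not isolated)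
17 | [15-(furan-2-yl)pentadeca-1,3-diyn-1-yl]trimethylsilane | C[Si](C)(C)C#CC#CCCCCCCCCCCCc1ccco1 | intermediate
18 | 2-(pentadeca-12,14-diyn-1-yl)furan | C#CC#CCCCCCCCCCCCc1ccco1 | intermediate
19 | lithium 15-(furan-2-yl)pentadeca-1,3-diyn-1-ide | [Li]C#CC#CCCCCCCCCCCCc1ccco1 | intermediate (not isolated)
20 | chloro[15-(furan-2-yl)pentadeca-1,3-diyn-1-yl]zinc | Cl[Zn]C#CC#CCCCCCCCCCCCc1ccco1 | intermediate (not isolated)
21 | 11-(furan-2-yl)undeca-4,6-diyn-1-yl 19-(furan-2-yl)nonadeca-5,7-diynoate | O=C(CCCC#CC#CCCCCCCCCCCCc1ccco1)OCCCC#CC#CCCCCc1ccco1 | target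

**Count**
Total steps: 11. Longest linear sequence: 7 (steps 1, 2, 3, 5, 6, 7, 11); step 4 and the long arm (steps 8, 9, 10, which draw on the solution from step 1) are side branches.

**Steps most likely to fail**

Step 11. Nickel may be drawn off into oligomerisation or carbometalation of the conjugated diynes, the diynylzinc may homocouple, or the alkyl radical may be reduced before it is captured. The fallback sets out from 14 and returns at 21; it gives up the sp3–sp union and builds the C19 acid at its central sp–sp bond instead. Bromide 14 is treated with lithium acetylide–ethylenediamine 5 in DMSO to give 2-(tridec-12-yn-1-yl)furan F1. Commercial hex-5-ynoic acid (OC(=O)CCCC#C) is brominated with NBS and catalytic AgNO3 in acetone to 6-bromohex-5-ynoic acid F2. Cadiot–Chodkiewicz coupling of F1 with F2 (CuCl, NH2OH·HCl, aq. n-BuNH2, then mild acidification) should give 19-(furan-2-yl)nonadeca-5,7-diynoic acid F3. Steglich esterification of F3 with diynol 9 (DCC, DMAP, CH2Cl2, 0 °C → rt) then gives 21.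

Step 9. The silylbutadiynide is a weak and thermally fragile nucleophile, so slow SN2 on the long-chain bromide may be outrun by decomposition of the anion or by elimination. The fallback sets out from 14 and returns at 18; it carries the diyne in masked form. Commercial (Z)-1-methoxybut-1-en-3-yne (CO/C=C\C#C) is lithiated with n-BuLi in THF at −78 °C to lithium (Z)-4-methoxybut-3-en-1-yn-1-ide F4, an ordinary and more nucleophilic acetylide. Alkylation of F4 by 14 in THF/HMPA gives 2-[(14Z)-15-methoxypentadec-14-en-12-yn-1-yl]furan F5. LDA (2.2 equiv, THF, −78 → 0 °C) then removes methanol by anti elimination and deprotonates the new terminus; quenching with aq. NH4Cl should give 18.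

Step 8. The mono-alkylation is statistical: double alkylation to the difurylundecane and difficult separation of the product from the high-boiling excess dibromide may both cut the supply of 14. The fallback sets out from 2 and returns at 14; it uses a monofunctional electrophile with a masked terminus. Commercial 11-bromoundecan-1-ol (OCCCCCCCCCCCBr) is silylated (TBSCl, imidazole, DMF) to [(11-bromoundecyl)oxy](tert-butyl)dimethylsilane F6. 2-Furyllithium 2, taken from the solution of step 1, is alkylated by F6 in THF to tert-butyl{[11-(furan-2-yl)undecyl]oxy}dimethylsilane F7. TBAF in THF gives 11-(furan-2-yl)undecan-1-ol F8, and Appel bromination (CBr4, PPh3, CH2Cl2, 0 °C) gives 14.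

**Further compounds**
F1 | step 11 | 2-(tridec-12-yn-1-yl)furan | C#CCCCCCCCCCCCc1ccco1
F2 | step 11 | 6-bromohex-5-ynoic acid | OC(=O)CCCC#CBr
F3 | step 11 | 19-(furan-2-yl)nonadeca-5,7-diynoic acid | OC(=O)CCCC#CC#CCCCCCCCCCCCc1ccco1
F4 | step 9 | lithium (Z)-4-methoxybut-3-en-1-yn-1-ide | CO/C=C\C#C[Li]
F5 | step 9 | 2-[(14Z)-15-methoxypentadec-14-en-12-yn-1-yl]furan | CO/C=C\C#CCCCCCCCCCCCc1ccco1
F6 | step 8 | [(11-bromoundecyl)oxy](tert-butyl)dimethylsilane | BrCCCCCCCCCCCO[Si](C)(C)C(C)(C)C
F7 | step 8 | tert-butyl{[11-(furan-2-yl)undecyl]oxy}dimethylsilane | CC(C)(C)[Si](C)(C)OCCCCCCCCCCCc1ccco1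
F8 | step 8 | 11-(furan-2-yl)undecan-1-ol | OCCCCCCCCCCCc1ccco1
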